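**Retrosynthetic overview**

1. The target is cut at the C8–CH2–C6' bridge into two identical (2S)-7-hydroxy-5-methoxyflavan units and one formaldehyde; this phenol–formaldehyde condensation is the last step.
2. Each flavan comes from its 4,4-(propane-1,3-diyldithio) derivative by C–S hydrogenolysis; the pyran O1–C2 bond comes from an intramolecular Mitsunobu inversion of a (1R)-benzylic alcohol.
3. Key disconnection C4–C3: the unprotected aryl dithiane, used as its trilithio derivative (C4 as an acyl anion equivalent), opens (S)-styrene oxide, which supplies C3, C2, ring B and the stereocentre.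
4. The aryl dithiane comes from 2,4-dihydroxy-6-methoxybenzaldehyde and propane-1,3-dithiol; no protecting groups are used.
5. Ring order: ring A and ring B are bought, the temporary dithiane ring is made first, ring C (pyran) is closed third, and the two flavans are joined last.

Assumption: 2,4-dihydroxy-6-methoxybenzaldehyde, (S)-styrene oxide (at least 98% ee), propane-1,3-dithiol and formalin are bought as catalogue chemicals.

**Route**

Step 1
Reactants: 1 2,4-dihydroxy-6-methoxybenzaldehyde
Product: 2 2-(2,4-dihydroxy-6-methoxyphenyl)-1,3-dithiane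
Conditions: HS(CH2)3SH (1.1 equiv), BF3·OEt2 (0.2 equiv), AcOH–CH2Cl2 (1:4), 0 °C → rt, 6 h
Reagents that add atoms: propane-1,3-dithiol, SCCCS
Why: BF3-catalysed dithioacetalisation (the dithiane-forming step of the Corey–Seebach sequence) is downhill even for this electron-rich, hydrogen-bonded salicylaldehyde, tolerates free phenols and creates no stereocentre.

Step 2
Reactants: 2 2-(2,4-dihydroxy-6-methoxyphenyl)-1,3-dithiane; 3 (S)-styrene oxide [(2S)-2-phenyloxirane]
Product: 6 (1R)-2-[2-(2,4-dihydroxy-6-methoxyphenyl)-1,3-dithian-2-yl]-1-phenylethan-1-ol, via trilithium trianion 4 (not isolated), via trilithium alkoxide 5 (not isolated)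
Conditions: n-BuLi (3.3 equiv), TMEDA (3.3 equiv), THF, −78 → −20 °C, 2 h; 3 (1.3 equiv), −20 → 0 °C, 12 h; aq. HCl to pH 6, 0 °C
Reagents that add atoms: none
Why: Proposed new method: the two phenols are deprotonated first and act as their own protection, the third equivalent of TMEDA-activated n-BuLi removes the dithiane C2–H (still acidified by two sulfur atoms although the bis-phenoxide ring gives no benzylic stabilisation), and the hindered, localised carbanion 4 (an acyl anion equivalent for C4) opens 3 by SN2 at the unsubstituted CH2, so the C4–C3 bond joins two carbons that are both electrophilic in the parent aldehyde and epoxide while the stereocentre of 3 is carried over untouched (it is named 1R only because the CIP priorities change); the closest known reaction type is the Corey–Seebach alkylation of lithiated O-protected 2-aryl-1,3-dithianes with epoxides, and polylithiated phenoxide enolates of polyhydroxyacetophenones show that such polyanions are workable in THF.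

Step 3
Reactants: 6 (1R)-2-[2-(2,4-dihydroxy-6-methoxyphenyl)-1,3-dithian-2-yl]-1-phenylethan-1-ol
Product: 8 (2S)-5-methoxy-2-phenyl-2,3-dihydrospiro[chromene-4,2'-[1,3]dithian]-7-ol, via oxyphosphonium zwitterion 7 (not isolated)
Conditions: PPh3 (1.5 equiv), DIAD (1.5 equiv), THF (0.02 M), 0 °C → rt, 4 h
Reagents that add atoms: none
Why: Intramolecular Mitsunobu etherification: the PPh3/DIAD betaine deprotonates the phenol and activates the secondary alcohol as 7, and only the ortho phenoxide can reach C2 (6-exo-tet, helped by the quaternary dithiane carbon), so ring C closes by SN2 with inversion (1R → 2S) while the remote 4-OH stays free under high dilution.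

Step 4
Reactants: 8 (2S)-5-methoxy-2-phenyl-2,3-dihydrospiro[chromene-4,2'-[1,3]dithian]-7-ol
Product: 9 (2S)-5-methoxy-2-phenyl-3,4-dihydro-2H-chromen-7-ol [(2S)-7-hydroxy-5-methoxyflavan]
Conditions: Raney Ni (W-2, excess), H2 (1 atm), EtOH, 25 °C, 2 h
Reagents that add atoms: none
Why: Mozingo reduction: Raney Ni hydrogenolyses both benzylic C–S bonds to leave the C4 methylene, as in the routine desulfurisation of 4-thio-substituted flavans, while the phenol, the aryl methyl ether and the cyclic benzylic ether at C2 survive at room temperature, so the 2S centre is not touched.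

Step 5
Reactants: 9 (2S)-5-methoxy-2-phenyl-3,4-dihydro-2H-chromen-7-ol (two molecules)
Product: 12 (2S)-8-{[(2S)-7-hydroxy-5-methoxy-2-phenyl-3,4-dihydro-2H-chromen-6-yl]methyl}-5-methoxy-2-phenyl-3,4-dihydro-2H-chromen-7-ol, via hydroxymethyl flavan 10 (not isolated), via ortho-quinone methide 11 (not isolated)
Conditions: 37% aq. CH2O (0.4 equiv), HCl (5 mol %), AcOH–EtOH (1:1), 25 °C, 16 h; reversed-phase HPLC, unreacted 9 recycled
Reagents that add atoms: formaldehyde, C=O
Why: Acid-catalysed phenol–formaldehyde condensation (Lederer–Manasse hydroxymethylation to 10, dehydration to 11, Friedel–Crafts-type addition of a second molecule of 9): C6 and C8 are both ortho to the 7-OH and similarly activated, so the 6,6', 6,8' and 8,8' dimers form together and the unsymmetrical 6,8' isomer 12 is statistically doubled (an estimated 35–45% based on CH2O after HPLC, whichever position starts the sequence), and no stereocentre is involved.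

**Compound list**

1 | 2,4-dihydroxy-6-methoxybenzaldehyde | COc1cc(O)cc(O)c1C=O | starting material
2 | 2-(2,4-dihydroxy-6-methoxyphenyl)-1,3-dithiane | COc1cc(O)cc(O)c1C1SCCCS1 | intermediate
3 | (S)-styrene oxide, (2S)-2-phenyloxirane | C1[C@@H](O1)c1ccccc1 | starting material
4 | trilithium salt of 2 deprotonated at both phenols and at dithiane C2 | [Li+].[Li+].[Li+].COc1cc([O-])cc([O-])c1[C-]1SCCCS1 | intermediate (not isolated)
5 | trilithium salt (two phenoxides, one secondary alkoxide) of 6 | [Li+].[Li+].[Li+].COc1cc([O-])cc([O-])c1C1(C[C@@H]([O-])c2ccccc2)SCCCS1 | intermediate (not isolated)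
6 | (1R)-2-[2-(2,4-dihydroxy-6-methoxyphenyl)-1,3-dithian-2-yl]-1-phenylethan-1-ol | COc1cc(O)cc(O)c1C1(C[C@@H](O)c2ccccc2)SCCCS1 | intermediate
7 | oxyphosphonium zwitterion of 6 (O-triphenylphosphonio at the carbinol, ortho phenoxide) | COc1cc(O)cc([O-])c1C1(C[C@@H](O[P+](c2ccccc2)(c2ccccc2)c2ccccc2)c2ccccc2)SCCCS1 | intermediate (not isolated)
8 | (2S)-5-methoxy-2-phenyl-2,3-dihydrospiro[chromene-4,2'-[1,3]dithian]-7-ol (propane-1,3-diyl dithioketal of (2S)-7-hydroxy-5-methoxyflavan-4-one) | COc1cc(O)cc2c1C1(C[C@@H](c3ccccc3)O2)SCCCS1 | intermediate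
9 | (2S)-5-methoxy-2-phenyl-3,4-dihydro-2H-chromen-7-ol, (2S)-7-hydroxy-5-methoxyflavan | COc1cc(O)cc2c1CC[C@@H](c1ccccc1)O2 | intermediate
10 | (2S)-8-(hydroxymethyl)-5-methoxy-2-phenyl-3,4-dihydro-2H-chromen-7-ol | COc1cc(O)c(CO)c2c1CC[C@@H](c1ccccc1)O2 | intermediate (not isolated)
11 | (2S)-5-methoxy-8-methylidene-2-phenyl-3,4-dihydro-2H-chromen-7(8H)-one (ortho-quinone methide) | COC1=CC(=O)C(=C)C2=C1CC[C@@H](c1ccccc1)O2 | intermediate (not isolated)
12 | (2S)-8-{[(2S)-7-hydroxy-5-methoxy-2-phenyl-3,4-dihydro-2H-chromen-6-yl]methyl}-5-methoxy-2-phenyl-3,4-dihydro-2H-chromen-7-ol (CNP0178097.1) | COc1cc(O)c(Cc2c(O)cc3c(c2OC)CC[C@@H](c2ccccc2)O3)c2c1CC[C@@H](c1ccccc1)O2 | target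

**Step count and risks**

Total step count: 5. Longest linear sequence: 5 (1 → 2 → 6 → 8 → 9 → 12).

Most likely to fail, first: step 2. The trianion 4 may not form cleanly or may stay insoluble. The fallback masks the phenols and uses an ordinary monoanion. It sets out from 2: NaH and MOMCl in DMF at 0 °C give 2-[2,4-bis(methoxymethoxy)-6-methoxyphenyl]-1,3-dithiane F1. Lithiation with n-BuLi (1.1 equiv, THF, −30 °C; the dithiane C–H is far more acidic than the ring C–H between the two acetals) and opening of 3 give (1R)-2-{2-[2,4-bis(methoxymethoxy)-6-methoxyphenyl]-1,3-dithian-2-yl}-1-phenylethan-1-ol F2. HCl in MeOH (2 M, 40 °C) removes both acetals, and the route is rejoined at 6.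

Second: step 5. The condensation is not regioselective, and if C8 is much more reactive than C6 the 8,8' dimer dominates; oligomers are a further loss. The fallback builds the bridge stepwise with a removable block on C8. It sets out from 9: NBS (1.0 equiv, CH2Cl2, −78 °C) gives (2S)-8-bromo-5-methoxy-2-phenyl-3,4-dihydro-2H-chromen-7-ol F3. A second portion of 9 with CH2O and morpholine (EtOH, rt, Mannich reaction; the C8 isomer is purified at this monomer stage) gives (2S)-5-methoxy-8-(morpholin-4-ylmethyl)-2-phenyl-3,4-dihydro-2H-chromen-7-ol F4. Heating F4 with F3 (toluene, 110 °C) releases 11 with no other nucleophile present, so only C6 of F3 can add, giving (2S)-8-bromo-6-{[(2S)-7-hydroxy-5-methoxy-2-phenyl-3,4-dihydro-2H-chromen-8-yl]methyl}-5-methoxy-2-phenyl-3,4-dihydro-2H-chromen-7-ol F5. Brief hydrogenolysis (H2 1 atm, Pd/C, NaOAc, MeOH) removes the bromine, and the route is rejoined at 12. This fallback rests on the assumption that C8, the less hindered position ortho to the phenol, is brominated and aminomethylated first.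

Third: step 4. Raney Ni may also cleave the benzylic C2–O bond or stall on the hindered dithioketal. The fallback hydrolyses the dithioketal and removes the carbonyl oxygen by ionic hydrogenation. It sets out from 8: MeI and CaCO3 in MeCN–H2O (9:1, 45 °C) give (2S)-7-hydroxy-5-methoxy-2-phenyl-2,3-dihydro-4H-chromen-4-one F6. NaBH4 in MeOH at 0 °C gives (2S)-5-methoxy-2-phenyl-3,4-dihydro-2H-chromene-4,7-diol F7 (both C4 epimers are used). Et3SiH and CF3CO2H in CH2Cl2 (−20 → 0 °C) reduce the ring-A-stabilised C4 cation, and the route is rejoined at 9.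

**Further compounds**

F1 | step 2 | 2-[2,4-bis(methoxymethoxy)-6-methoxyphenyl]-1,3-dithiane | COc1cc(OCOC)cc(OCOC)c1C1SCCCS1
F2 | step 2 | (1R)-2-{2-[2,4-bis(methoxymethoxy)-6-methoxyphenyl]-1,3-dithian-2-yl}-1-phenylethan-1-ol | COc1cc(OCOC)cc(OCOC)c1C1(C[C@@H](O)c2ccccc2)SCCCS1
F3 | step 5 | (2S)-8-bromo-5-methoxy-2-phenyl-3,4-dihydro-2H-chromen-7-ol | COc1cc(O)c(Br)c2c1CC[C@@H](c1ccccc1)O2
F4 | step 5 | (2S)-5-methoxy-8-(morpholin-4-ylmethyl)-2-phenyl-3,4-dihydro-2H-chromen-7-ol | COc1cc(O)c(CN3CCOCC3)c2c1CC[C@@H](c1ccccc1)O2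
F5 | step 5 | (2S)-8-bromo-6-{[(2S)-7-hydroxy-5-methoxy-2-phenyl-3,4-dihydro-2H-chromen-8-yl]methyl}-5-methoxy-2-phenyl-3,4-dihydro-2H-chromen-7-ol | COc1cc(O)c(Cc2c(O)c(Br)c3c(c2OC)CC[C@@H](c2ccccc2)O3)c2c1CC[C@@H](c1ccccc1)O2
F6 | step 4 | (2S)-7-hydroxy-5-methoxy-2-phenyl-2,3-dihydro-4H-chromen-4-one | COc1cc(O)cc2c1C(=O)C[C@@H](c1ccccc1)O2
F7 | step 4 | (2S)-5-methoxy-2-phenyl-3,4-dihydro-2H-chromene-4,7-diol (C4 epimers) | COc1cc(O)cc2c1C(O)C[C@@H](c1ccccc1)O2
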